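The rate constants stand for no real mixture.

A molecule of starting material stands at a fork: it opens by itself to the open intermediate, or protic impurity quenches it.

| flask | starting material | partner | protic impurity | remark | time |
|---|---|---|---|---|---|
| oak | 0.050 M | 0.800 equiv | 0.0150 M | one stirred flow tank at steady state, fed with the mixture as stated, mean residence time 25.0 h |  |
| larch | 0.050 M | 0.800 equiv | 0.0150 M | one stirred flow tank at steady state, fed with the mixture as stated, mean residence time 5.0 h |  |
| maple | 0.050 M (fed, over 4.00 h) | 0.800 equiv | 0.0150 M | a stirred flask in which starting material is dosed at a steady rate over 4.00 h without added volume, worked up at 5.0 h | 5.0 h |
| birch | 0.050 M | 0.800 equiv | 0.0150 M | a closed flask charged with all of it at once and left for 5.0 h | 5.0 h |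

    open intermediate + second intermediate → target (k1 = 2.93 M⁻¹ h⁻¹)
    starting material → open intermediate (k2 = 0.314 h⁻¹)
    2 second intermediate → homo product (k3 = 0.0599 M⁻¹ h⁻¹)
    starting material + protic impurity → quenched substrate (k4 = 15.7 M⁻¹ h⁻¹)
    partner → second intermediate (k5 = 0.0969 h⁻¹)

1. the set-up with the highest amount of open intermediate at the outlet or at the end, in percent of the starting material put in ("none" if the first two lie within 2 percentage points) (oak / larch / maple / birch / none)
2. amount of open intermediate at the outlet or at the end, in percent of the starting material put in, oak
3. amount of open intermediate at the outlet or at the end, in percent of the starting material put in, larch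
4. amount of open intermediate at the outlet or at the end, in percent of the starting material put in, maple
5. amount of open intermediate at the outlet or at the end, in percent of the starting material put in, birch

1. Opening runs at 0.314 h⁻¹ and quenching at the pseudo-first-order rate k4 times the impurity present, so starting material cancels from their ratio. Neither partner nor second intermediate enters either step.
2. Two amounts therefore set the fork: the impurity present and the even-odds level, the impurity at which both routes run equally fast, 40.0% of the charge. The fork share, the chance of opening, is that level divided by the sum of the two amounts.
3. Impurity starts at 30.0% of the charge, less than the even-odds level, so the opening share at the start is 57.1%.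
4. My own reckoning for birch applies that share to the whole charge and gives 57.1%, a rough figure that ignores falling impurity, starting material still unreacted at the end, and the losses to coupling. Birch's time of 5.0 h is shorter than the 7.2 h half-life of partner by step 5 alone, while oak's mean residence time of 25.0 h is longer, so I expect birch to beat oak; larch and maple stay unreckoned.

The forecast gives oak 38.8%, larch 44.5%, maple 44.8% and birch 57.7%, which is above my figure for birch, and concludes: “Birch is best.”

The simulation gives oak 38.8%, larch 44.4%, maple 45.0% and birch 57.8%, so birch is best, as the forecast said.

At 5.0 h, birch has 13.1% starting material and 5.24% target, so quenching took 23.8% of the charge, leaving impurity at 6.20% and a fork share of 86.6%. Maple at its end, with 31.1% starting material and 2.99% target, had lost 21.0% to quenching, leaving a share of 81.6%. Applying those shares to the remaining starting material gives an estimate of about 74.4% of the charge opened in birch and about 73.4% in maple. Birch is not at rest at 5.0 h: after 50.0 h its open intermediate stands at 13.7%, which by that estimate puts about 60.7% of the charge in target.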